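**Strategy.** The route rests on disconnecting the C22–C23 bond: the cyclopentane (C22–C26) is unravelled to a spiro-cyclobutane on C26 and an oxirane across C15–C22. The key step exploits the quaternary C22 that is shared by piperidine, cyclopentane and δ-lactone and carries C23 anti to O17 next to the N-bearing C26. Lewis-acid opening of the oxirane at C22 triggers a strain-releasing 1,2-shift from C26 to C22, N4 collects the charge as a ketimine, and the C15 alkoxide closes the lactone, all in one operation. The precursor is a trans-fused spiro[cyclobutane–piperidine] epoxide with a free N–H, a methyl propanoate arm on C22 and C7 masked as a dioxolane.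

Key step: step 12

Remark on the chemistry: atoms are numbered C1 to C26 in the order in which they stand in the target SMILES (N4, O5 the N-oxide oxygen, O17/C18/O19 the lactone). Compound 1 is taken as a commercial starting material.

Step 1
Reactants: 1 1,4-dioxaspiro[4.5]dec-6-en-8-one
Product: 2 7-iodo-1,4-dioxaspiro[4.5]dec-6-en-8-one
Conditions: I2, pyridine, CH2Cl2, 0 °C → rt
Reagents that add atoms: iodine, II
Why: α-Iodination of the enone by pyridine conjugate addition, enolate iodination and elimination places iodine on C14, where it later steers the CBS reduction and serves as the handle for the acetyl group.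

Step 2
Reactants: 2 7-iodo-1,4-dioxaspiro[4.5]dec-6-en-8-one
Product: 3 (8R)-7-iodo-1,4-dioxaspiro[4.5]dec-6-en-8-ol
Conditions: (S)-2-methyl-CBS-oxazaborolidine (10 mol%), BH3·SMe2, THF, −20 °C
Reagents that add atoms: none
Why: Corey–Bakshi–Shibata reduction in which the iodovinyl arm acts as the large group, so the (S)-catalyst should deliver hydride to give the (R)-carbinol at C13, the only stereocentre set by a chiral reagent and the one from which all others descend.

Step 3
Reactants: 3 (8R)-7-iodo-1,4-dioxaspiro[4.5]dec-6-en-8-ol
Product: 5 (8R)-7-iodo-1,4-dioxaspiro[4.5]dec-6-en-8-yl carbamate, via trichloroacetyl carbamate 4 (not isolated)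
Conditions: Cl3CC(O)NCO, CH2Cl2, 0 °C; then K2CO3, MeOH/H2O, rt
Reagents that add atoms: trichloroacetyl isocyanate, O=C=NC(=O)C(Cl)(Cl)Cl
Why: Carbamoylation of the allylic alcohol with an acyl isocyanate followed by mild methanolysis of the trichloroacetyl group gives the primary carbamate without touching the C13 stereocentre.

Step 4
Reactants: 5 (8R)-7-iodo-1,4-dioxaspiro[4.5]dec-6-en-8-yl carbamate
Product: 8 benzyl N-[(6S)-7-iodo-1,4-dioxaspiro[4.5]dec-7-en-6-yl]carbamate, via allyl cyanate 6 (not isolated), via allyl isocyanate 7 (not isolated)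
Conditions: (CF3CO)2O, Et3N, CH2Cl2, −20 → 0 °C; then BnOH, 40 °C
Reagents that add atoms: benzyl alcohol, OCc1ccccc1
Why: Allyl cyanate-to-isocyanate [3,3]-sigmatropic rearrangement: dehydration of the carbamate gives the cyanate, which rearranges suprafacially so that nitrogen arrives at C6 on the ring face that oxygen leaves at C13 (1,3-chirality transfer), and benzyl alcohol traps the isocyanate.

Step 5
Reactants: 8 benzyl N-[(6S)-7-iodo-1,4-dioxaspiro[4.5]dec-7-en-6-yl]carbamate
Product: 10 benzyl N-[(6R)-7-acetyl-1,4-dioxaspiro[4.5]dec-7-en-6-yl]carbamate, via ethoxyvinyl diene 9 (not isolated)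
Conditions: CH2=C(OEt)SnBu3, Pd(PPh3)4 (5 mol%), LiCl, dioxane, 90 °C; then 1 M HCl, THF, 0 °C
Reagents that add atoms: tributyl(1-ethoxyvinyl)stannane, CCOC(=C)[Sn](CCCC)(CCCC)CCCC; water, O
Why: Stille coupling of the alkenyl iodide with an acetyl-anion equivalent and brief cold hydrolysis of the enol ether, which is far more labile than the dioxolane, install C15 and C22 as the acetyl group on C14.

Step 6
Reactants: 10 benzyl N-[(6R)-7-acetyl-1,4-dioxaspiro[4.5]dec-7-en-6-yl]carbamate
Product: 11 1-[(6R,7S)-6-amino-1,4-dioxaspiro[4.5]decan-7-yl]ethan-1-one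
Conditions: H2 (1 atm), Pd/C, AcOH (1.1 equiv), EtOH, rt
Reagents that add atoms: none
Why: Catalytic hydrogenation saturates the enone C=C bond and hydrogenolyses the benzyl carbamate in one operation; C14 is α to the ketone, so any cis isomer converges on the trans (diequatorial) arrangement drawn for 11 during step 7.

Step 7
Reactants: 11 1-[(6R,7S)-6-amino-1,4-dioxaspiro[4.5]decan-7-yl]ethan-1-one; 12 cyclobutanone
Product: 14 trans-fused spiro-piperidone (C15 ketone), via N-cyclobutylidene amine 13 (not isolated)
Conditions: MgSO4, CH2Cl2, rt; then TsOH·H2O (1.2 equiv), toluene, 70 °C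
Reagents that add atoms: none
Why: Intramolecular Mannich reaction in which the methyl-ketone enol (C22) attacks the strained cyclobutyl iminium carbon C26 in the only ring size open to it (6-endo), while the ring fusion at C14, still α to the C15 ketone, settles as the trans-fused piperidone with both ring bonds equatorial.

Step 8
Reactants: 14 trans-fused spiro-piperidone (C15 ketone)
Product: 16 α-methylene spiro-piperidone (C21=C22), via Mannich base 15 (not isolated)
Conditions: (CH2O)n, PhNHMe·CF3CO2H (2.5 equiv), THF, reflux; 14 charged as its CF3CO2H salt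
Reagents that add atoms: formaldehyde (as paraformaldehyde), C=O
Why: Mannich aminomethylation with N-methylaniline followed by β-elimination can give an exocyclic methylene only at C22, the one α-carbon with two hydrogens, and the ring nitrogen is masked as its ammonium salt.

Step 9
Reactants: 16 α-methylene spiro-piperidone (C21=C22)
Product: 17 tertiary allylic alcohol (C15 carbinol, both epimers)
Conditions: MeLi, CeCl3, THF, −78 °C
Reagents that add atoms: methyllithium, [Li]C
Why: The organocerium reagent should add 1,2 to the hindered enone without conjugate addition or enolisation and so installs C16; the configuration at C15 is immaterial because this carbon becomes sp2 in step 10.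

Step 10
Reactants: 17 tertiary allylic alcohol (C15 carbinol, both epimers)
Product: 19 tetrahydropyridine methyl ester (C15=C22 alkene), via ketene acetal 18 (not isolated)
Conditions: MeC(OMe)3, EtCO2H (1.3 equiv), xylenes, 140 °C
Reagents that add atoms: trimethyl orthoacetate, CC(OC)(OC)OC
Why: Johnson–Claisen rearrangement in which the mixed ketene acetal on O–C15 shifts to C21, forming the C20–C21 bond, delivering the methyl propanoate arm and moving the alkene into the ring as the tetrasubstituted C15=C22 bond with no regiochemical choice.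

Step 11
Reactants: 19 tetrahydropyridine methyl ester (C15=C22 alkene)
Product: 20 spiro-cyclobutane piperidine epoxide (oxirane oxygen anti to C13)
Conditions: CF3CO2H (1.1 equiv), CH2Cl2, 0 °C; then mCPBA, 0 °C; cold aq NaHCO3
Reagents that add atoms: 3-chloroperbenzoic acid, OOC(=O)c1cccc(Cl)c1
Why: Peracid epoxidation of the electron-rich tetrasubstituted alkene with the amine protected from N-oxidation as its ammonium salt; attack is expected on the face opposite the pseudoaxial cyclobutane methylene on C26 and opposite C13, helped by hydrogen bonding to the axial N–H (ammonium-directed), which sets C15 and C22 together.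

Step 12
Reactants: 20 spiro-cyclobutane piperidine epoxide (oxirane oxygen anti to C13)
Product: 22 ketimine lactone, via hydroxy ester ketimine 21 (not isolated)
Conditions: MgBr2·OEt2 (2.5 equiv), CH2Cl2, −40 → 23 °C; then 40 °C
Reagents that add atoms: none
Why: Proposed new method: magnesium coordinates the oxirane oxygen, the C22–O bond lengthens and the cyclobutane bond C26–C23 lying antiperiplanar to it migrates to C22 with inversion, while the axial lone pair of N4 stabilises C26 as an iminium that loses its N–H proton to give the ketimine; the closest known reaction type is the Lewis-acid semipinacol ring expansion of 1-(oxiranyl)cyclobutanols, with the amine in the role of the hydroxyl donor. The cyclopentane is closed by this 1,2-shift (ring expansion of the four-membered ring) and the δ-lactone by 6-exo-trig attack of the freed C15 alkoxide on the ester carbonyl C18. The new quaternary centre C22 is controlled by the stereospecific anti migration, so the oxirane face chosen in step 11 fixes O17 on C15 and puts C23 on the opposite face of C22, leaving C21 cis to O17 as lactonisation requires. The step needs cleavage of C22–O and not C15–O, and migration and not attack by nitrogen: strain release together with nitrogen assistance is available only for ionisation at C22, the two cyclobutane methylenes are equivalent so there is no choice of migrating group, and the ring holds N4 gauche to the C22–O bond so that it cannot displace the oxygen itself.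

Step 13
Reactants: 22 ketimine lactone; 23 bromoacetone
Product: 25 pyrrole lactone, via N-acetonyl iminium bromide 24 (not isolated)
Conditions: NaHCO3, MeCN, 60 °C
Reagents that add atoms: none
Why: Chichibabin-type pyrrole annulation: N-alkylation of the cyclic ketimine by the α-bromoketone, enamine formation toward C25 (the only α-CH2), aldol attack on the ketone carbon C2 and dehydration should give the N4–C3=C2(CH3)–C25=C26 pyrrole with the methyl on the β-carbon.

Step 14
Reactants: 25 pyrrole lactone
Product: 26 pyrrolidine lactone (H2, H25, H26 cis; C7 dioxolane)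
Conditions: H2 (60 bar), Rh/Al2O3, AcOH, 40 °C
Reagents that add atoms: none
Why: Heterogeneous hydrogenation of the N-alkylpyrrole takes up all hydrogens from one catalyst face, which sets H2, H25 and H26 mutually cis, and delivery is expected on the face away from the axial C16 methyl that sits 1,3-syn-axial over C26 and N4 (as with 3-axially substituted cyclohexyl systems), giving H26 syn to C21 and the cis-fused cyclopentane–piperidine junction.

Step 15
Reactants: 26 pyrrolidine lactone (H2, H25, H26 cis; C7 dioxolane)
Product: 27 C7 ketone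
Conditions: 2 M HCl, THF, 45 °C; then aq NaHCO3
Reagents that add atoms: water, O
Why: Acid hydrolysis of the dioxolane releases the C7 ketone, while the protonated amine and the tertiary δ-lactone should survive aqueous acid and C6 keeps its equatorial nitrogen, the preferred arrangement of this α-amino ketone.

Step 16
Reactants: 27 C7 ketone
Product: 29 C11-allyl ketone (allyl axial; trans to N4 across C7), via silyl enol ether 28 (not isolated)
Conditions: Me3SiOTf, Et3N, CH2Cl2, 0 °C; then (CH2=CHCH2O)2CO, Pd2(dba)3 (2.5 mol%), PPh3, Bu4N[Ph3SiF2] (0.35 equiv), THF, 25 °C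
Reagents that add atoms: diallyl carbonate, C=CCOC(=O)OCC=C
Why: Soft enolisation silylates only the ketone, toward the accessible C11 methylene, and leaves the comparably acidic δ-lactone alone, and Tsuji allylation of the silyl enol ether then forms the C10–C11 bond under neutral conditions by stereoelectronically preferred axial attack on the enolate of the trans-fused ring.

Step 17
Reactants: 29 C11-allyl ketone (allyl axial; trans to N4 across C7)
Product: 31 primary alcohol (C8–OH), via pinacol boronate 30 (not isolated)
Conditions: HBpin, [Ir(cod)Cl]2 (1.5 mol%), dppm, CH2Cl2, rt; then NaBO3·4H2O, THF/H2O, rt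
Reagents that add atoms: sodium perborate, [Na+].[Na+].O[B-]1(O)OO[B-](O)(O)OO1
Why: Iridium-catalysed anti-Markovnikov hydroboration with pinacolborane should engage only the terminal alkene, sparing the hindered ketone and the lactone, and perborate oxidises the C–B bond to the C8 alcohol without epimerising C11.

Step 18
Reactants: 31 primary alcohol (C8–OH)
Product: 32 keto aldehyde
Conditions: Dess–Martin periodinane, NaHCO3, CH2Cl2, 0 °C → rt
Reagents that add atoms: none
Why: Dess–Martin oxidation gives the aldehyde under buffered, non-enolising conditions, so the axial C11 centre α to the ketone should be preserved.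

Step 19
Reactants: 32 keto aldehyde
Product: 33 tertiary amine with the C7=C8 cyclopentene (N-deoxy target)
Conditions: TiCl3(DME)1.5, Zn–Cu, DME, 25 °C → reflux, slow addition
Reagents that add atoms: none
Why: Intramolecular McMurry coupling joins C7 and C8: pinacol-type C–C bond formation at room temperature locks the ring before C11 can epimerise, and deoxygenation at reflux gives the C7=C8 alkene regiospecifically, the lactone carbonyl being too remote to compete.

Step 20
Reactants: 33 tertiary amine with the C7=C8 cyclopentene (N-deoxy target)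
Product: 34 target N-oxide (CNP0566793.5)
Conditions: mCPBA (1.05 equiv), CH2Cl2, −40 → 0 °C
Reagents that add atoms: 3-chloroperbenzoic acid, OOC(=O)c1cccc(Cl)c1
Why: Amine N-oxidation is much faster than epoxidation of the trisubstituted alkene at low temperature, and the ring fusions leave N4 a single lone-pair direction (cis to H26), so only one N-oxide configuration can form.

**Compound list**

1 | 1,4-dioxaspiro[4.5]dec-6-en-8-one | O=C1CCC2(OCCO2)C=C1 | starting material
2 | 7-iodo-1,4-dioxaspiro[4.5]dec-6-en-8-one | O=C1CCC2(OCCO2)C=C1I | intermediate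
3 | (8R)-7-iodo-1,4-dioxaspiro[4.5]dec-6-en-8-ol | O[C@@H]1CCC2(OCCO2)C=C1I | intermediate
4 | (8R)-7-iodo-1,4-dioxaspiro[4.5]dec-6-en-8-yl N-(trichloroacetyl)carbamate | ClC(Cl)(Cl)C(=O)NC(=O)O[C@@H]1CCC2(OCCO2)C=C1I | intermediate (not isolated)
5 | (8R)-7-iodo-1,4-dioxaspiro[4.5]dec-6-en-8-yl carbamate | NC(=O)O[C@@H]1CCC2(OCCO2)C=C1I | intermediate
6 | (8R)-7-iodo-1,4-dioxaspiro[4.5]dec-6-en-8-yl cyanate | N#CO[C@@H]1CCC2(OCCO2)C=C1I | intermediate (not isolated)
7 | (6S)-7-iodo-6-isocyanato-1,4-dioxaspiro[4.5]dec-7-ene | O=C=N[C@H]1C2(OCCO2)CCC=C1I | intermediate (not isolated)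
8 | benzyl N-[(6S)-7-iodo-1,4-dioxaspiro[4.5]dec-7-en-6-yl]carbamate | O=C(OCc1ccccc1)N[C@H]1C2(OCCO2)CCC=C1I | intermediate
9 | benzyl N-[(6R)-7-(1-ethoxyethenyl)-1,4-dioxaspiro[4.5]dec-7-en-6-yl]carbamate | O=C(OCc1ccccc1)N[C@H]1C2(OCCO2)CCC=C1C(=C)OCC | intermediate (not isolated)
10 | benzyl N-[(6R)-7-acetyl-1,4-dioxaspiro[4.5]dec-7-en-6-yl]carbamate | O=C(OCc1ccccc1)N[C@H]1C2(OCCO2)CCC=C1C(C)=O | intermediate
11 | 1-[(6R,7S)-6-amino-1,4-dioxaspiro[4.5]decan-7-yl]ethan-1-one (trans) | N[C@H]1C2(OCCO2)CCC[C@@H]1C(C)=O | intermediate
12 | cyclobutanone | O=C1CCC1 | starting material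
13 | 1-[(6R,7S)-6-(cyclobutylideneamino)-1,4-dioxaspiro[4.5]decan-7-yl]ethan-1-one | C1CC(C1)=N[C@H]1C2(OCCO2)CCC[C@@H]1C(C)=O | intermediate (not isolated)
14 | trans-fused spiro-piperidone: 8',8'-ethylenedioxy-octahydrospiro[cyclobutane-1,2'-quinolin]-4'-one (ring N4–C6–C14–C15(=O)–C22–C26; H6 and H14 trans) | N1[C@H]2C3(OCCO3)CCC[C@@H]2C(=O)CC11CCC1 | intermediate
15 | Mannich base of 14: 3'-[(N-methylanilino)methyl] at C22 (C22 epimers) | N1[C@H]2C3(OCCO3)CCC[C@@H]2C(=O)C(CN(C)c2ccccc2)C11CCC1 | intermediate (not isolated)
16 | α-methylene spiro-piperidone (exocyclic C21=C22 next to the C15 ketone) | N1[C@H]2C3(OCCO3)CCC[C@@H]2C(=O)C(=C)C11CCC1 | intermediate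
17 | tertiary allylic alcohol: C15 carbinol bearing C16, exocyclic C21=C22 (C15 epimers) | N1[C@H]2C3(OCCO3)CCC[C@@H]2C(C)(O)C(=C)C11CCC1 | intermediate
18 | 1-methoxyethenyl ether of 17 on O–C15 (mixed ketene acetal) | N1[C@H]2C3(OCCO3)CCC[C@@H]2C(C)(OC(=C)OC)C(=C)C11CCC1 | intermediate (not isolated)
19 | tetrahydropyridine methyl ester: C15(CH3)=C22 alkene, methyl propanoate arm on C22, spiro-cyclobutane at C26, C7 dioxolane | N1[C@H]2C3(OCCO3)CCC[C@@H]2C(C)=C(CCC(=O)OC)C11CCC1 | intermediate
20 | C15–C22 epoxide of 19, oxirane oxygen anti to C13 (key-step precursor) | N1[C@H]2C3(OCCO3)CCC[C@@H]2[C@@]2(C)O[C@@]2(CCC(=O)OC)C11CCC1 | intermediate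
21 | ring-expanded hydroxy ester ketimine (C15–OH, methyl ester, N4=C26, cyclopentane C22–C26) | N1[C@H]2C3(OCCO3)CCC[C@@H]2[C@@](C)(O)[C@]2(CCC(=O)OC)CCCC2=1 | intermediate (not isolated)
22 | ketimine lactone (N4=C26; cyclopentane fused at C22–C26; δ-lactone O17–C18 cis-fused at C15–C22; C7 dioxolane) | N1[C@H]2C3(OCCO3)CCC[C@@H]2[C@@]2(C)OC(=O)CC[C@]23CCCC3=1 | intermediate
23 | bromoacetone | CC(=O)CBr | starting material
24 | N-(2-oxopropyl) iminium bromide of 22 | CC(=O)C[N+]=1[C@H]2C3(OCCO3)CCC[C@@H]2[C@@]2(C)OC(=O)CC[C@]23CCCC3=1.[Br-] | intermediate (not isolated)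
25 | pyrrole lactone (pyrrole N4–C3=C2(CH3)–C25=C26) | Cc1cn2[C@H]3C4(OCCO4)CCC[C@@H]3[C@@]3(C)OC(=O)CC[C@]34CCc1c24 | intermediate
26 | pyrrolidine lactone, H2/H25/H26 cis and syn to C21, C7 dioxolane | C[C@@H]1CN2[C@H]3C4(OCCO4)CCC[C@@H]3[C@@]3(C)OC(=O)CC[C@]34CC[C@H]1[C@@H]42 | intermediate
27 | C7 ketone of 26 | C[C@@H]1CN2[C@H]3C(=O)CCC[C@@H]3[C@@]3(C)OC(=O)CC[C@]34CC[C@H]1[C@@H]42 | intermediate
28 | trimethylsilyl enol ether of 27 (C7=C11) | C[C@@H]1CN2[C@H]3C(O[Si](C)(C)C)=CCC[C@@H]3[C@@]3(C)OC(=O)CC[C@]34CC[C@H]1[C@@H]42 | intermediate (not isolated)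
29 | C11-allyl ketone, allyl axial and trans to N4 across C7 | C[C@@H]1CN2[C@H]3C(=O)[C@H](CC=C)CC[C@@H]3[C@@]3(C)OC(=O)CC[C@]34CC[C@H]1[C@@H]42 | intermediate
30 | pinacol boronate at C8 of the C11 propyl chain | C[C@@H]1CN2[C@H]3C(=O)[C@H](CCCB5OC(C)(C)C(C)(C)O5)CC[C@@H]3[C@@]3(C)OC(=O)CC[C@]34CC[C@H]1[C@@H]42 | intermediate (not isolated)
31 | primary alcohol (C11–CH2CH2CH2OH) | C[C@@H]1CN2[C@H]3C(=O)[C@H](CCCO)CC[C@@H]3[C@@]3(C)OC(=O)CC[C@]34CC[C@H]1[C@@H]42 | intermediate
32 | keto aldehyde (C7 ketone, C8 aldehyde) | C[C@@H]1CN2[C@H]3C(=O)[C@H](CCC=O)CC[C@@H]3[C@@]3(C)OC(=O)CC[C@]34CC[C@H]1[C@@H]42 | intermediate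
33 | tertiary amine with the C7=C8 cyclopentene (N-deoxy target) | C[C@@H]1CN2[C@H]3C4=CCC[C@@H]4CC[C@@H]3[C@@]3(C)OC(=O)CC[C@]34CC[C@H]1[C@@H]42 | intermediate
34 | target N-oxide CNP0566793.5 | C[C@@H]1C[N@+]2([O-])[C@H]3C4=CCC[C@@H]4CC[C@@H]3[C@@]3(C)OC(=O)CC[C@]34CC[C@H]1[C@@H]42 | target

**Totals.** Total step count: 20. Longest linear sequence: 20 steps (1 → 34); cyclobutanone and bromoacetone enter as purchased reagents.

**Steps most likely to fail**

1. Step 12 (key step). The oxirane may ionise at C15 instead of C22 (leading to a Meinwald-type shift or ester participation), or the Lewis acid may be held by the amine so that nitrogen assistance is lost. The fallback builds C22 by aldol chemistry and sets out from enone 10. Reduction of the C=C bond alone with [(Ph3P)CuH]6 and PhSiH3 gives benzyl N-[(6R,7S)-7-acetyl-1,4-dioxaspiro[4.5]decan-6-yl]carbamate F1. Purchased methyl 3-(2-oxocyclopentyl)propanoate is brominated at its tertiary α-carbon (Br2, CH2Cl2) to methyl 3-(1-bromo-2-oxocyclopentyl)propanoate F2. SmI2 (THF, −78 °C) converts F2 into its samarium enolate, which adds to the methyl ketone of F1 in a Reformatsky-type aldol reaction; the tertiary aldolate lactonises onto the ester to give the Cbz-protected keto lactone F3, from which the diastereomer with C16 syn to C23 has to be separated. Hydrogenolysis (H2, Pd/C) frees the amine, which condenses with the cyclopentanone and rejoins the route at ketimine lactone 22. This is known chemistry but gives up the stereospecificity of the 1,2-shift.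

2. Step 14. The pyrrole may adsorb on the methyl-bearing face, or hydrogen may be taken up stepwise, which would place H26 anti to C21 or scramble the all-cis relationship; both faces at C26 are hindered (axial C16 methyl on one, the C21 methylene on the other), so this face selectivity is the least certain stereochemical call in the route. The fallback sets out from pyrrole 25 and reduces it in two stages. NaBH(OAc)3 in CF3CO2H/CH2Cl2 at 0 °C should add hydride to C26 of the C3-protonated pyrrolium from the side away from the axial C16 methyl, as bulky hydrides do with 3-axially substituted six-membered rings, giving the 3-pyrroline F4 with the C2=C25 alkene intact. Hydrogenation of that tetrasubstituted alkene (H2, PtO2, AcOH) can then occur only on the convex face syn to H26, and the sequence returns to pyrrolidine 26.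

3. Step 16. Axial selectivity may erode during C–C bond formation, or the enolate released by desilylation may exchange protons with the lactone and equilibrate C11 to the more stable equatorial epimer. The fallback sets out from silyl enol ether 28 and adds it to acrolein in a Mukaiyama–Michael reaction (BF3·OEt2, i-PrOH, CH2Cl2, −78 °C), in which no free enolate is formed. Axial attack would give keto aldehyde 32 directly, bypassing 29, 30 and 31 and making no new compound.

**Further compounds**

F1 | step 12 | benzyl N-[(6R,7S)-7-acetyl-1,4-dioxaspiro[4.5]decan-6-yl]carbamate | O=C(OCc1ccccc1)N[C@H]1C2(OCCO2)CCC[C@@H]1C(C)=O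
F2 | step 12 | methyl 3-(1-bromo-2-oxocyclopentyl)propanoate (racemic) | COC(=O)CCC1(Br)CCCC1=O
F3 | step 12 | Cbz-protected keto lactone (cyclopentanone C26=O, δ-lactone at C15–C22) | O=C(OCc1ccccc1)N[C@H]1C2(OCCO2)CCC[C@@H]1[C@@]1(C)OC(=O)CC[C@]12CCCC2=O
F4 | step 14 | 3-pyrroline lactone (C2=C25 alkene, H26 syn to C21) | CC=1CN2[C@H]3C4(OCCO4)CCC[C@@H]3[C@@]3(C)OC(=O)CC[C@]34CCC1[C@@H]42
F0 | step 16 | none | none
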